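**Retrosynthetic overview**

1. Numbering follows the geranylgeranyl skeleton: C1 is the CH2O carbon, C1–C9 the side chain, and the ring is C10 (stereogenic CH), C11 (bearing the exocyclic CH2), C12, C13, C14 (three CH2) and C15 (CMe2). The last disconnections are the malonate half-ester C–O bond (Meldrum's acid on the allylic alcohol) and a temporary hydroxyl on C13 (Barton–McCombie removal).
2. Enabling feature: in the only ring, the exocyclic methylene on C11 is joined through the ring CH2 C12 to C13. Once C13 carries OH this is a 3-methylidenecyclohexanol, the retron of a type 2 carbonyl-ene reaction, so the ring is opened across C12–C13 to an acyclic aldehyde (C13=O) with an isopropenyl group on C10.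
3. That aldehyde is a δ,ε-unsaturated carbonyl compound (O=C13–C14–C15–C10–C11=C12) with quaternary C15 next to C10, the retron of an oxy-Cope rearrangement. The precursor is therefore a linear (13R)-13-hydroxygeranylgeranyl silyl ether: anionic oxy-Cope (C15–C10 bond, chirality transfer from C13 to C10), then ene closure (C12–C13) without isolation.
4. The linear dienol comes from (2E,6E)-farnesol (C1–C12) and prenal (C13–C15 and one methyl): allylic oxidation at C12, chloride, α-selective allylbarium addition, then oxidation and CBS reduction to set C13.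
5. Ring order: the single carbocycle is formed once, in step 7; the silyl ether on O1 is the only protecting group.

Key step: step 7

Remark on the chemistry: (2E,6E)-farnesol is taken as the commercially available single geometric isomer. The carbinol centre created on C13 in step 7 is carried as a mixture of epimers, because steps 8 and 9 remove it.

**Route**

Step 1
Reactants: 1 (2E,6E)-farnesol; 2 tert-butyl(chloro)diphenylsilane
Product: 3 tert-butyl{[(2E,6E)-3,7,11-trimethyldodeca-2,6,10-trien-1-yl]oxy}diphenylsilane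
Conditions: imidazole, CH2Cl2, 0 °C to rt
Reagents that add atoms: tert-butyl(chloro)diphenylsilane (2), CC(C)(C)[Si](Cl)(c1ccccc1)c1ccccc1
Why: Silylation of the primary allylic alcohol should give an ether that withstands the later base, Lewis acid and radical steps.

Step 2
Reactants: 3 farnesyl silyl ether
Product: 4 (2E,6E,10E)-12-[(tert-butyldiphenylsilyl)oxy]-2,6,10-trimethyldodeca-2,6,10-trien-1-ol
Conditions: SeO2 (cat.), t-BuOOH, salicylic acid (cat.), CH2Cl2, 0 °C to rt, stopped at partial conversion
Reagents that add atoms: tert-butyl hydroperoxide, CC(C)(C)OO (oxygen relayed by catalytic selenium dioxide, O=[Se]=O)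
Why: Riley-type allylic oxidation (ene reaction, then [2,3]-shift) should attack the (E)-methyl of the terminal isopropylidene group, since the C2 alkene is deactivated by the allylic oxygen and the C6 alkene is more hindered, giving the (E)-allylic alcohol.

Step 3
Reactants: 4 allylic alcohol
Product: 5 tert-butyl{[(2E,6E,10E)-12-chloro-3,7,11-trimethyldodeca-2,6,10-trien-1-yl]oxy}diphenylsilane
Conditions: PPh3, CCl4, MeCN, rt
Reagents that add atoms: carbon tetrachloride, ClC(Cl)(Cl)Cl
Why: The Appel reaction should replace the primary allylic hydroxyl by chloride through SN2 attack on the alkoxyphosphonium ion, without allylic transposition or loss of the (E) geometry.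

Step 4
Reactants: 5 allylic chloride; 6 3-methylbut-2-enal (prenal)
Product: 8 (2E,6E,10E,13RS)-1-[(tert-butyldiphenylsilyl)oxy]-3,7,11,15-tetramethylhexadeca-2,6,10,14-tetraen-13-ol, via allylbarium chloride 7 (not isolated)
Conditions: BaI2, lithium biphenylide (2 equiv, from Li and biphenyl), THF, rt, to give activated barium; 5, −78 °C; then 6, −78 °C; aq. NH4Cl
Reagents that add atoms: 3-methylbut-2-enal (6), CC(C)=CC=O
Why: Allylbarium reagents form from allylic chlorides at −78 °C with retention of alkene geometry and add to aldehydes at the unsubstituted α-carbon (α-selective carbonyl allylation), and 1,2-addition is expected on the β,β-disubstituted enal; the carbinol centre is formed without control and is corrected in steps 5 and 6.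

Step 5
Reactants: 8 racemic dienol
Product: 9 (2E,6E,10E)-1-[(tert-butyldiphenylsilyl)oxy]-3,7,11,15-tetramethylhexadeca-2,6,10,14-tetraen-13-one
Conditions: activated MnO2 (excess), CH2Cl2, rt
Reagents that add atoms: none
Why: Manganese dioxide oxidation of the secondary allylic alcohol is heterogeneous and neutral, so the β,γ-alkene (C10=C11) should not migrate into conjugation.

Step 6
Reactants: 9 dienone
Product: 10 (2E,6E,10E,13R)-1-[(tert-butyldiphenylsilyl)oxy]-3,7,11,15-tetramethylhexadeca-2,6,10,14-tetraen-13-ol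
Conditions: (S)-Me-CBS oxazaborolidine [(S)-1-methyl-3,3-diphenyltetrahydro-1H,3H-pyrrolo[1,2-c][1,3,2]oxazaborole, C18H20BNO] (15 mol%), catecholborane, toluene, −78 °C; aq. NaOH work-up
Reagents that add atoms: none
Why: In the Corey–Bakshi–Shibata reduction the 2-methylprop-1-enyl group acts as the large substituent and the allylic CH2 as the small one, so the (S)-catalyst should deliver hydride to give the (13R)-carbinol, while catecholborane at −78 °C avoids hydroboration and conjugate reduction.

Step 7
Reactants: 10 (13R)-dienol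
Product: 14 (4S)-4-{(3E,7E)-9-[(tert-butyldiphenylsilyl)oxy]-3,7-dimethylnona-3,7-dien-1-yl}-5,5-dimethyl-3-methylidenecyclohexan-1-ol (both C1 epimers), via potassium alkoxide 11 (not isolated), via potassium enolate 12 (not isolated), via aldehyde 13 (not isolated)
Conditions: KH (1.2 equiv), 18-crown-6 (1.2 equiv), THF, 0 °C to rt; transfer into AcOH (1.5 equiv)/THF, −78 °C; THF removed in vacuo; CH2Cl2, Me2AlCl (3 equiv), −78 to −20 °C; aq. NaHCO3
Reagents that add atoms: none
Why: KH converts 10 into alkoxide 11, whose 1,5-diene (C15=C14–C13(O−)–C12–C11=C10) undergoes an anionic oxy-Cope [3,3]-shift through a chair transition state, making the C15–C10 bond and giving enolate 12; protonation releases the δ,ε-unsaturated aldehyde 13, and Me2AlCl then triggers a type 2 intramolecular carbonyl-ene reaction in which the CH2 terminus (C12) of the isopropenyl group bonds to the aldehyde carbon C13 while a hydrogen of the isopropenyl methyl passes to oxygen. The closest known reaction types are the potassium-alkoxide-accelerated oxy-Cope rearrangement of acyclic 1,5-dien-3-ols and the Me2AlCl-promoted cyclisation of 5-methylhex-5-enals to 3-methylidenecyclohexanols, and thermal oxy-Cope/ene tandems are also known. The six-membered ring closes at C12–C13 in a 6-exo-trig sense at the carbonyl carbon with the alkene engaged through both of its carbons (endo), the tether being attached to the central carbon of the ene unit, so that the new C11=CH2 double bond is necessarily exocyclic. The C10 stereocentre is set in the sigmatropic step by chirality transfer from (13R): the (10E)-alkene places C9 equatorial and the oxyanion is held equatorial because the axial site on C13 is syn-diaxial to one C15 methyl and close to the C11 methyl, which corresponds to (4R) in 13 and to the (S) configuration of the final ring; the carbinol centre formed on C13 in the ene step is not controlled and is erased in steps 8 and 9. Needed are the [3,3]-shift over retro-allylation of 11 (secured by the irreversible enolate formation and by the poorly stabilised allyl anion that cleavage would require) and hydrogen transfer from the methyl group rather than from C10–H (secured by the geometry of the bicyclic ene transition state and by Me2AlCl acting as proton scavenger, which prevents alkene migration and epimerisation at C10).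

Step 8
Reactants: 14 ring alcohol; 15 1,1'-thiocarbonyldiimidazole
Product: 16 O-[(4S)-4-{(3E,7E)-9-[(tert-butyldiphenylsilyl)oxy]-3,7-dimethylnona-3,7-dien-1-yl}-5,5-dimethyl-3-methylidenecyclohexyl] 1H-imidazole-1-carbothioate (both C1 epimers)
Conditions: DMAP (cat.), 1,2-dichloroethane, 70 °C
Reagents that add atoms: 1,1'-thiocarbonyldiimidazole (15), S=C(n1ccnc1)n1ccnc1
Why: Thioacylation of the unhindered secondary alcohol should give the imidazolide needed for Barton–McCombie deoxygenation without touching the alkenes or the silyl ether.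

Step 9
Reactants: 16 thiocarbonylimidazolide
Product: 17 tert-butyl({(2E,6E)-9-[(1S)-2,2-dimethyl-6-methylidenecyclohexyl]-3,7-dimethylnona-2,6-dien-1-yl}oxy)diphenylsilane
Conditions: Bu3SnH, AIBN (cat.), toluene, 90 °C
Reagents that add atoms: none
Why: In the Barton–McCombie deoxygenation the secondary C13 radical should be reduced by Bu3SnH faster than it can undergo 1,2-vinyl shift or cyclisation onto the remote alkenes, which removes the temporary hydroxyl and leaves C10 untouched.

Step 10
Reactants: 17 silyl ether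
Product: 18 (2E,6E)-9-[(1S)-2,2-dimethyl-6-methylidenecyclohexyl]-3,7-dimethylnona-2,6-dien-1-ol
Conditions: Bu4NF, THF, 0 °C to rt
Reagents that add atoms: none
Why: Fluoride-induced desilylation should free the primary allylic alcohol under conditions that do not affect the alkenes.

Step 11
Reactants: 18 allylic alcohol; 19 Meldrum's acid (2,2-dimethyl-1,3-dioxane-4,6-dione)
Product: 20 3-({(2E,6E)-9-[(1S)-2,2-dimethyl-6-methylidenecyclohexyl]-3,7-dimethylnona-2,6-dien-1-yl}oxy)-3-oxopropanoic acid (target)
Conditions: Meldrum's acid (1.1 equiv), toluene, 90 °C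
Reagents that add atoms: Meldrum's acid (19), CC1(C)OC(=O)CC(=O)O1
Why: Acylation of the alcohol by ring-opening of Meldrum's acid with loss of acetone should give the malonic acid half-ester directly, below the temperature of decarboxylation.

**Compound list**

1 | (2E,6E)-farnesol | CC(C)=CCC/C(C)=C/CC/C(C)=C/CO | starting material
2 | tert-butyl(chloro)diphenylsilane | CC(C)(C)[Si](Cl)(c1ccccc1)c1ccccc1 | starting material
3 | tert-butyl{[(2E,6E)-3,7,11-trimethyldodeca-2,6,10-trien-1-yl]oxy}diphenylsilane | CC(C)=CCC/C(C)=C/CC/C(C)=C/CO[Si](c1ccccc1)(c1ccccc1)C(C)(C)C | intermediate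
4 | (2E,6E,10E)-12-[(tert-butyldiphenylsilyl)oxy]-2,6,10-trimethyldodeca-2,6,10-trien-1-ol | OC/C(C)=C/CC/C(C)=C/CC/C(C)=C/CO[Si](c1ccccc1)(c1ccccc1)C(C)(C)C | intermediate
5 | tert-butyl{[(2E,6E,10E)-12-chloro-3,7,11-trimethyldodeca-2,6,10-trien-1-yl]oxy}diphenylsilane | ClC/C(C)=C/CC/C(C)=C/CC/C(C)=C/CO[Si](c1ccccc1)(c1ccccc1)C(C)(C)C | intermediate
6 | 3-methylbut-2-enal (prenal) | CC(C)=CC=O | starting material
7 | chloro{(2E,6E,10E)-12-[(tert-butyldiphenylsilyl)oxy]-2,6,10-trimethyldodeca-2,6,10-trien-1-yl}barium | Cl[Ba]C/C(C)=C/CC/C(C)=C/CC/C(C)=C/CO[Si](c1ccccc1)(c1ccccc1)C(C)(C)C | intermediate (not isolated)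
8 | (2E,6E,10E,13RS)-1-[(tert-butyldiphenylsilyl)oxy]-3,7,11,15-tetramethylhexadeca-2,6,10,14-tetraen-13-ol (racemic) | CC(C)=CC(O)C/C(C)=C/CC/C(C)=C/CC/C(C)=C/CO[Si](c1ccccc1)(c1ccccc1)C(C)(C)C | intermediate
9 | (2E,6E,10E)-1-[(tert-butyldiphenylsilyl)oxy]-3,7,11,15-tetramethylhexadeca-2,6,10,14-tetraen-13-one | CC(C)=CC(=O)C/C(C)=C/CC/C(C)=C/CC/C(C)=C/CO[Si](c1ccccc1)(c1ccccc1)C(C)(C)C | intermediate
10 | (2E,6E,10E,13R)-1-[(tert-butyldiphenylsilyl)oxy]-3,7,11,15-tetramethylhexadeca-2,6,10,14-tetraen-13-ol | CC(C)=C[C@H](O)C/C(C)=C/CC/C(C)=C/CC/C(C)=C/CO[Si](c1ccccc1)(c1ccccc1)C(C)(C)C | intermediate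
11 | potassium (2E,6E,10E,13R)-1-[(tert-butyldiphenylsilyl)oxy]-3,7,11,15-tetramethylhexadeca-2,6,10,14-tetraen-13-olate | CC(C)=C[C@H]([O-])C/C(C)=C/CC/C(C)=C/CC/C(C)=C/CO[Si](c1ccccc1)(c1ccccc1)C(C)(C)C.[K+] | intermediate (not isolated)
12 | potassium (1E,4R,7E,11E)-13-[(tert-butyldiphenylsilyl)oxy]-3,3,7,11-tetramethyl-4-(prop-1-en-2-yl)trideca-1,7,11-trien-1-olate | [K+].[O-]/C=C/C(C)(C)[C@@H](C(C)=C)CC/C(C)=C/CC/C(C)=C/CO[Si](c1ccccc1)(c1ccccc1)C(C)(C)C | intermediate (not isolated)
13 | (4R,7E,11E)-13-[(tert-butyldiphenylsilyl)oxy]-3,3,7,11-tetramethyl-4-(prop-1-en-2-yl)trideca-7,11-dienal | O=CCC(C)(C)[C@@H](C(C)=C)CC/C(C)=C/CC/C(C)=C/CO[Si](c1ccccc1)(c1ccccc1)C(C)(C)C | intermediate (not isolated)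
14 | (4S)-4-{(3E,7E)-9-[(tert-butyldiphenylsilyl)oxy]-3,7-dimethylnona-3,7-dien-1-yl}-5,5-dimethyl-3-methylidenecyclohexan-1-ol (both C1 epimers) | C=C1CC(O)CC(C)(C)[C@@H]1CC/C(C)=C/CC/C(C)=C/CO[Si](c1ccccc1)(c1ccccc1)C(C)(C)C | intermediate
15 | 1,1'-thiocarbonyldiimidazole | S=C(n1ccnc1)n1ccnc1 | starting material
16 | O-[(4S)-4-{(3E,7E)-9-[(tert-butyldiphenylsilyl)oxy]-3,7-dimethylnona-3,7-dien-1-yl}-5,5-dimethyl-3-methylidenecyclohexyl] 1H-imidazole-1-carbothioate (both C1 epimers) | C=C1CC(OC(=S)n2ccnc2)CC(C)(C)[C@@H]1CC/C(C)=C/CC/C(C)=C/CO[Si](c1ccccc1)(c1ccccc1)C(C)(C)C | intermediate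
17 | tert-butyl({(2E,6E)-9-[(1S)-2,2-dimethyl-6-methylidenecyclohexyl]-3,7-dimethylnona-2,6-dien-1-yl}oxy)diphenylsilane | C=C1CCCC(C)(C)[C@@H]1CC/C(C)=C/CC/C(C)=C/CO[Si](c1ccccc1)(c1ccccc1)C(C)(C)C | intermediate
18 | (2E,6E)-9-[(1S)-2,2-dimethyl-6-methylidenecyclohexyl]-3,7-dimethylnona-2,6-dien-1-ol | C=C1CCCC(C)(C)[C@@H]1CC/C(C)=C/CC/C(C)=C/CO | intermediate
19 | Meldrum's acid (2,2-dimethyl-1,3-dioxane-4,6-dione) | CC1(C)OC(=O)CC(=O)O1 | starting material
20 | 3-({(2E,6E)-9-[(1S)-2,2-dimethyl-6-methylidenecyclohexyl]-3,7-dimethylnona-2,6-dien-1-yl}oxy)-3-oxopropanoic acid | C=C1CCCC(C)(C)[C@@H]1CC/C(C)=C/CC/C(C)=C/COC(=O)CC(=O)O | target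

**Step count and risks**

Total step count: 11. Longest linear sequence: 11 steps (1 to 20).

Steps most likely to fail:

1. Step 7. The alkoxide may fragment by retro-allylation (heterolysis of C12–C13) faster than the congested [3,3]-shift that joins the gem-dimethyl terminus to C10, or chirality transfer may erode through a competing chair with axial oxyanion or a boat. Fallback, setting out from 4 and coming back to the route at 13: alcohol 4 is acylated with 2-methylpropanoyl chloride (pyridine, DMAP) to the isobutyrate F1. An enantioselective Ireland–Claisen rearrangement mediated by a chiral 2-bromo-4,5-diphenyl-1,3-bis(4-methylphenylsulfonyl)-1,3,2-diazaborolidine and Et3N (CH2Cl2, −78 to 4 °C; the reagent antipode is chosen to give 3R) forms the C15–C10 bond and gives the acid F2. LiAlH4 reduces F2 to the neopentyl alcohol F3, Dess–Martin periodinane gives the aldehyde F4, and Wittig methoxymethylenation (Ph3P=CHOMe) gives the enol ether F5. Mild aqueous acid hydrolysis of F5 then delivers 13, which is isolated and cyclised with Me2AlCl to 14 as in the second half of step 7.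

2. Step 4. Metallotropic equilibration of the allylmetal may cost α-regioselectivity or (E)-geometry, or the electron-transfer reagent may reductively cleave the allylic silyl ether. Fallback, setting out from 5 and coming back at 9: chloride 5 is displaced by PhSO2Na (DMF, rt) to the allylic sulfone F6. Its α-sulfonyl carbanion (n-BuLi, 2 equiv, THF, −78 °C) is acylated with methyl 3-methylbut-2-enoate to the β-keto sulfone F7. Reductive desulfonylation with SmI2 (divalent samarium, THF/MeOH, −78 °C) gives 9 after α-protonation.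

3. Step 6. The catalyst may discriminate poorly between the 2-methylprop-1-enyl and allylic CH2 flanks of the ketone, or the β,γ-alkene of 9 may drift into conjugation before reduction. Fallback, setting out from 8 and coming back at 10: racemic 8 is esterified with (2S)-2-methoxy-2-phenylacetic acid (DCC, DMAP, CH2Cl2). The diastereomeric esters are separated by chromatography into the (13R)-ester F8 and the (13S)-ester F9, which is set aside. Saponification of F8 (LiOH, THF/H2O) gives 10.

**Further compounds**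

F1 | step 7 | (2E,6E,10E)-12-[(tert-butyldiphenylsilyl)oxy]-2,6,10-trimethyldodeca-2,6,10-trien-1-yl 2-methylpropanoate | CC(C)C(=O)OC/C(C)=C/CC/C(C)=C/CC/C(C)=C/CO[Si](c1ccccc1)(c1ccccc1)C(C)(C)C
F2 | step 7 | (3R,6E,10E)-12-[(tert-butyldiphenylsilyl)oxy]-2,2,6,10-tetramethyl-3-(prop-1-en-2-yl)dodeca-6,10-dienoic acid | OC(=O)C(C)(C)[C@@H](C(C)=C)CC/C(C)=C/CC/C(C)=C/CO[Si](c1ccccc1)(c1ccccc1)C(C)(C)C
F3 | step 7 | (3R,6E,10E)-12-[(tert-butyldiphenylsilyl)oxy]-2,2,6,10-tetramethyl-3-(prop-1-en-2-yl)dodeca-6,10-dien-1-ol | OCC(C)(C)[C@@H](C(C)=C)CC/C(C)=C/CC/C(C)=C/CO[Si](c1ccccc1)(c1ccccc1)C(C)(C)C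
F4 | step 7 | (3R,6E,10E)-12-[(tert-butyldiphenylsilyl)oxy]-2,2,6,10-tetramethyl-3-(prop-1-en-2-yl)dodeca-6,10-dienal | O=CC(C)(C)[C@@H](C(C)=C)CC/C(C)=C/CC/C(C)=C/CO[Si](c1ccccc1)(c1ccccc1)C(C)(C)C
F5 | step 7 | tert-butyl{[(2E,6E,10R)-13-methoxy-3,7,11,11-tetramethyl-10-(prop-1-en-2-yl)trideca-2,6,12-trien-1-yl]oxy}diphenylsilane (12E/12Z mixture) | COC=CC(C)(C)[C@@H](C(C)=C)CC/C(C)=C/CC/C(C)=C/CO[Si](c1ccccc1)(c1ccccc1)C(C)(C)C
F6 | step 4 | tert-butyl{[(2E,6E,10E)-12-(benzenesulfonyl)-3,7,11-trimethyldodeca-2,6,10-trien-1-yl]oxy}diphenylsilane | O=S(=O)(C/C(C)=C/CC/C(C)=C/CC/C(C)=C/CO[Si](c1ccccc1)(c1ccccc1)C(C)(C)C)c1ccccc1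
F7 | step 4 | (2E,6E,10E,12RS)-12-(benzenesulfonyl)-1-[(tert-butyldiphenylsilyl)oxy]-3,7,11,15-tetramethylhexadeca-2,6,10,14-tetraen-13-one | CC(C)=CC(=O)C(S(=O)(=O)c1ccccc1)/C(C)=C/CC/C(C)=C/CC/C(C)=C/CO[Si](c1ccccc1)(c1ccccc1)C(C)(C)C
F8 | step 6 | (2E,6E,10E,13R)-1-[(tert-butyldiphenylsilyl)oxy]-3,7,11,15-tetramethylhexadeca-2,6,10,14-tetraen-13-yl (2S)-2-methoxy-2-phenylacetate | CO[C@H](C(=O)O[C@@H](C=C(C)C)C/C(C)=C/CC/C(C)=C/CC/C(C)=C/CO[Si](c1ccccc1)(c1ccccc1)C(C)(C)C)c1ccccc1
F9 | step 6 | (2E,6E,10E,13S)-1-[(tert-butyldiphenylsilyl)oxy]-3,7,11,15-tetramethylhexadeca-2,6,10,14-tetraen-13-yl (2S)-2-methoxy-2-phenylacetate | CO[C@H](C(=O)O[C@H](C=C(C)C)C/C(C)=C/CC/C(C)=C/CC/C(C)=C/CO[Si](c1ccccc1)(c1ccccc1)C(C)(C)C)c1ccccc1
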